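**Assumptions.** Locants are daucane numbering: C1 is the quaternary ring-fusion carbon, C4 is C(OH)iPr, C5 is the ring-fusion CH, C6 is CH–O-acyl, C8 is C(=CH2) and C9 is CHOH. The target is (1R,4R,5S,6S,9S), meaning 15-Me β, 4-OH β, 5-H α, 6-O α and 9-OH α. The chiral NHC–Ag precatalyst in Step 2 is treated as a purchasable catalyst, and its enantiomer is chosen to give the (R) centre.

## Retrosynthetic overview
1. Ferugin comes from phenol desilylation, preceded by isomerisation of an 8α,9α-epoxide to the allylic alcohol and by α-face epoxidation of O-silyl ferutinin.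
2. O-Silyl ferutinin comes from jaeschkeanadiol by selective acylation of the C6-OH with 4-silyloxybenzoic acid.
3. The seven-membered ring is formed last, by ring-closing metathesis at C8=C9 of a fully substituted cyclopentane diene.
4. C4 is set by isopropyl-cerium addition to the cyclopentanone, and C5/C6 by an anti boron aldol with 3-methylbut-3-enal.
5. C1 is set by Cu/NHC asymmetric conjugate addition of Me3Al to 3-allylcyclopentenone. The five-membered ring is present in the starting material.

## Route

**Step 1**
Reactants: 1 (3-ethoxycyclopent-2-en-1-one); 2 (allylmagnesium bromide)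
Product: 3 (3-(prop-2-en-1-yl)cyclopent-2-en-1-one)
Conditions: 2 (1.2 equiv), Et2O/THF, 0 °C; then 1 M HCl, 0 °C, 15 min
Reagents that add atoms: allylmagnesium bromide, C=CC[Mg]Br
Why: Stork–Danheiser transposition, in which 1,2-addition to the vinylogous ester and brief cold acid hydrolysis give the β-allyl enone without moving the allyl double bond into conjugation; no stereocentre is formed.

**Step 2**
Reactants: 3; 4 (trimethylaluminium); 5 (trimethylsilyl triflate)
Product: 6 ({[(3R)-3-methyl-3-(prop-2-en-1-yl)cyclopent-1-en-1-yl]oxy}trimethylsilane)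
Conditions: Me3Al (3 equiv), Cu(OTf)2 (5 mol %), chiral sulfonate-NHC·Ag complex (2.5 mol %), THF, −78 °C; then TMSOTf, Et3N, −78 → 0 °C
Reagents that add atoms: Me3Al, C[Al](C)C; TMSOTf, C[Si](C)(C)OS(=O)(=O)C(F)(F)F
Why: NHC–Cu-catalysed asymmetric conjugate addition to a β-substituted cyclopentenone, where the catalyst selects the enone face to set quaternary C1 as R, and O-silylation of the aluminium enolate fixes the enolate at C4=C5, the hindered side that direct deprotonation cannot reach.

**Step 3** (side branch)
Reactants: 7 (3-methylbut-3-en-1-ol)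
Product: 8 (3-methylbut-3-enal)
Conditions: Dess–Martin periodinane, NaHCO3, CH2Cl2, 0 °C; filtered solution used at once
Reagents that add atoms: none
Why: Dess–Martin oxidation under buffered, amine-free conditions gives the β,γ-unsaturated aldehyde without isomerisation to prenal.

**Step 4**
Reactants: 6; 8
Product: 9 ((2S,3R)-2-[(1S)-1-hydroxy-3-methylbut-3-en-1-yl]-3-methyl-3-(prop-2-en-1-yl)cyclopentan-1-one)
Conditions: n-Bu2BOTf, CH2Cl2, 0 °C (Si→B exchange); 8, −78 °C; pH 7 buffer, H2O2, MeOH; chromatography
Reagents that add atoms: 3-methylbut-3-enal, CC(=C)CC=O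
Why: Boron aldol through a Zimmerman–Traxler chair, in which the ring-locked (E)-enolate gives the anti adduct (5S,6S) and the aldehyde attacks the face bearing the small C1 methyl, anti to the larger allyl group, so C6 ends up trans to C10; the non-basic conditions spare the sensitive aldehyde.

**Step 5**
Reactants: 9; 10 (isopropyllithium)
Product: 11 ((1R,2S,3R)-2-[(1S)-1-hydroxy-3-methylbut-3-en-1-yl]-3-methyl-1-(propan-2-yl)-3-(prop-2-en-1-yl)cyclopentan-1-ol)
Conditions: anhydrous CeCl3 (4 equiv), i-PrLi (3.8 equiv), THF, −78 °C; aq NH4Cl
Reagents that add atoms: isopropyllithium, [Li]C(C)C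
Why: Imamoto organocerium 1,2-addition, which suppresses enolisation, reduction and retro-aldol; the first equivalent forms the C6 alkoxide, and iPr then adds from the α face, anti to the adjacent C5 side chain and the 1,3-related C1 methyl, giving the 4β-OH (4R).

**Step 6**
Reactants: 11
Product: 12 (jaeschkeanadiol, (3R,3aS,4S,8aR)-6,8a-dimethyl-3-(propan-2-yl)-1,2,3a,4,5,8-hexahydroazulene-3,4-diol)
Conditions: Grubbs II (5 mol %), 1,4-benzoquinone (10 mol %), CH2Cl2 (2 mM), reflux; recrystallise
Reagents that add atoms: none
Why: Ring-closing metathesis of the allyl and methallyl termini loses ethylene and closes the trans-fused cycloheptene with the trisubstituted C8=C9 alkene, leaving all four existing stereocentres untouched.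

**Step 7** (side branch)
Reactants: 13 (4-hydroxybenzoic acid); 14 (tert-butyldimethylsilyl chloride)
Product: 15 (4-[(tert-butyldimethylsilyl)oxy]benzoic acid)
Conditions: TBSCl (2.3 equiv), imidazole, DMF, rt; then K2CO3, THF/MeOH/H2O, rt; pH 4 work-up
Reagents that add atoms: TBSCl, CC(C)(C)[Si](C)(C)Cl
Why: Bis-silylation followed by selective hydrolysis of the labile silyl ester masks the phenol so the acid cannot acylate itself.

**Step 8**
Reactants: 12; 15
Product: 16 (ferutinin O-TBS ether, the C6 4-(TBSO)benzoate of jaeschkeanadiol)
Conditions: 15, 2,4,6-trichlorobenzoyl chloride, Et3N, PhMe; then 12, DMAP, 60 °C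
Reagents that add atoms: acid 15, CC(C)(C)[Si](C)(C)Oc1ccc(cc1)C(=O)O
Why: Yamaguchi esterification acylates only the secondary C6-OH because the tertiary C4-OH is inert, and C6 keeps its configuration since the C–O bond is not broken.

**Step 9**
Reactants: 16; 17 (m-chloroperoxybenzoic acid)
Product: 18 ((8R,9S)-8α,9α-epoxide of 16)
Conditions: mCPBA (1.2 equiv), NaHCO3, CH2Cl2, 0 °C
Reagents that add atoms: mCPBA, OOC(=O)c1cccc(Cl)c1
Why: Prilezhaev epoxidation of the only alkene occurs from the α face, because the axial angular C15 methyl shields the β face while the C6 ester is equatorial; this sets C9–O as α, and the buffer prevents acid-induced transannular opening.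

**Step 10**
Reactants: 18
Product: 19 (ferugin O-TBS ether: 8(14)-ene, 9α-OH)
Conditions: Et2Al(TMP) (from LiTMP + Et2AlCl, 5 equiv), PhMe, 0 °C; Rochelle salt work-up
Reagents that add atoms: none
Why: Yamamoto aluminium-amide isomerisation of an epoxide to an allylic alcohol by syn β-elimination removes a proton from the C14 methyl, the alkyl group cis to the epoxide H, giving the exocyclic methylene; the C9–O bond is never broken so 9S is retained, and the non-enolisable hindered benzoate and the aryl silyl ether survive the non-nucleophilic base.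

**Step 11**
Reactants: 19
Product: 20 (ferugin)
Conditions: TBAF/AcOH (1:1, 1.2 equiv), THF, 0 °C
Reagents that add atoms: none
Why: Buffered fluoride desilylation cleaves the aryl silyl ether within minutes without acyl migration or ester cleavage, and no stereocentre is affected.

## Compound list
1 | 3-ethoxycyclopent-2-en-1-one | CCOC1=CC(=O)CC1 | starting material
2 | allylmagnesium bromide | C=CC[Mg]Br | starting material
3 | 3-allylcyclopent-2-en-1-one | C=CCC1=CC(=O)CC1 | intermediate
4 | trimethylaluminium | C[Al](C)C | starting material
5 | trimethylsilyl triflate | C[Si](C)(C)OS(=O)(=O)C(F)(F)F | starting material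
6 | (R)-3-allyl-3-methylcyclopent-1-enyl TMS ether | C[Si](C)(C)OC1=C[C@@](C)(CC=C)CC1 | intermediate
7 | 3-methylbut-3-en-1-ol | CC(=C)CCO | starting material
8 | 3-methylbut-3-enal | CC(=C)CC=O | intermediate
9 | anti-aldol ketone (2S,3R,1'S) | CC(=C)C[C@H](O)[C@@H]1[C@](C)(CCC1=O)CC=C | intermediate
10 | isopropyllithium | [Li]C(C)C | starting material
11 | diene diol (1R,2S,3R,1'S) | CC(=C)C[C@H](O)[C@@H]1[C@](C)(CC[C@@]1(O)C(C)C)CC=C | intermediate
12 | jaeschkeanadiol | CC1=CC[C@]2(CC[C@]([C@@H]2[C@H](C1)O)(C(C)C)O)C | intermediate
13 | 4-hydroxybenzoic acid | OC(=O)c1ccc(O)cc1 | starting material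
14 | TBSCl | CC(C)(C)[Si](C)(C)Cl | starting material
15 | 4-(TBSO)benzoic acid | CC(C)(C)[Si](C)(C)Oc1ccc(cc1)C(=O)O | intermediate
16 | ferutinin O-TBS ether | CC1=CC[C@]2(CC[C@]([C@@H]2[C@H](C1)OC(=O)c3ccc(O[Si](C)(C)C(C)(C)C)cc3)(C(C)C)O)C | intermediate
17 | mCPBA | OOC(=O)c1cccc(Cl)c1 | starting material
18 | 8α,9α-epoxyferutinin O-TBS ether | C[C@@]12C[C@H](OC(=O)c3ccc(O[Si](C)(C)C(C)(C)C)cc3)[C@@H]4[C@](C)(CC[C@@]4(O)C(C)C)C[C@@H]1O2 | intermediate
19 | ferugin O-TBS ether | C=C1C[C@H](OC(=O)c2ccc(O[Si](C)(C)C(C)(C)C)cc2)[C@@H]2[C@](C)(CC[C@@]2(O)C(C)C)C[C@@H]1O | intermediate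
20 | ferugin | C=C1C[C@H](OC(=O)c2ccc(O)cc2)[C@@H]2[C@](C)(CC[C@@]2(O)C(C)C)C[C@@H]1O | target

## Summary
Total steps: 11.
Longest linear sequence: 9 (Steps 1, 2, 4, 5, 6, 8, 9, 10, 11).

**Most likely to fail**
1. **Step 4.** Facial selectivity depends only on methyl versus allyl at C1, so the C5 diastereomer ratio may be modest, and the aldehyde is fragile. Fallback: reverse the order of bond formation. Attach the C6 carbinol side chain to C5 of 3-allylcyclopentenone first, via the 2-bromo ketal, lithiation and addition to 8, with C6 set by asymmetric ketone reduction. Then deliver the angular methyl intramolecularly from a C6–O–SiMe2CH2Br tether by radical conjugate cyclisation and protodesilylation. The tether forces Me cis to C6, which gives the trans ring fusion.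
2. **Step 2.** The 3-allyl enone can isomerise to the conjugated dienone, and the ee on this substrate is untested. Fallback: catalytic asymmetric 1,2-allylation of commercial 3-methylcyclopent-2-enone, followed by anionic oxy-Cope rearrangement (KH, 18-crown-6). The 1,3-chirality transfer builds C1 and produces the same C4=C5 enolate, which is silylated to 6.
3. **Step 10.** Competing transannular attack of the C4 alkoxide on C8, attack on the ester, or endocyclic elimination could intervene. Fallback: skip the epoxide and use a Schenck ene reaction on 16 (1O2, TPP, hν, then PPh3). Oxygen is delivered to C9 from the α face with the alkene shifting to C8=C14, and regioisomers are separated.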